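## Retrosynthetic overview

1. Target 27 ⇒ desilylation, C-16 acetylation and nitrile-to-aldehyde reduction of 24; 24 ⇒ B-alkyl Suzuki disconnection at C-13/C-14 (iridal numbering) into ring fragment 11 and vinyl iodide 22.
2. 11 ⇒ Horner–Wadsworth–Emmons olefination of ketone 9 ⇐ Nef reaction ⇐ methylenation of aldehyde 6.
3. 6 ⇒ amine-catalysed nitro-Michael/aldol domino of α-methyl enal 3 (a cross-metathesis product) with 5-nitropentan-2-one; this sets C-6, C-10 and C-11 from achiral materials.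
4. 22 ⇒ catalytic asymmetric alkenylzinc addition of alkyne 15 [from (S)-citronellal, made by organocatalytic transfer hydrogenation of citral] to iodo enal 19.
5. Ring order: the only ring, the cyclohexane, is closed in step 2; everything afterwards is exocyclic or acyclic.

Assumption: 1, 4 and 10 are taken as catalogue compounds (1 and 4 are otherwise one step from pent-4-en-1-ol and from nitromethane plus methyl vinyl ketone).

## Route

**Step 1**
Reactants: 1 tert-butyldimethyl(pent-4-en-1-yloxy)silane; 2 methacrolein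
Product: 3 (2E)-6-[(tert-butyldimethylsilyl)oxy]-2-methylhex-2-enal
Conditions: second-generation Hoveyda–Grubbs catalyst (2 mol %), 2 (3 equiv), CH2Cl2, 40 °C
Reagents that add atoms: none
Why: Olefin cross-metathesis of a terminal alkene with excess methacrolein gives the trisubstituted enal with high E selectivity under thermodynamic control; no stereocentre is formed.

**Step 2**
Reactants: 3 (2E)-6-[(tert-butyldimethylsilyl)oxy]-2-methylhex-2-enal; 4 5-nitropentan-2-one
Product: 6 (1S,2S,5S,6S)-6-{3-[(tert-butyldimethylsilyl)oxy]propyl}-2-hydroxy-1,2-dimethyl-5-nitrocyclohexane-1-carbaldehyde, via Michael adduct 5 (not isolated)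
Conditions: 9-amino-9-deoxy-epi-quinidine (20 mol %), CF3CO2H (30 mol %), toluene, 40 °C, 48 h
Reagents that add atoms: none
Why: Proposed new method: an iminium–enamine relay in which the cinchona primary amine condenses with the α-branched enal 3 (secondary amines do not activate such enals), the nitronate of 4 adds to the Si face of C-3 of the iminium ion and so sets C-6 (sense assigned by analogy with this catalyst family on acyclic enones and not verified for this substrate; the quinine-derived pseudoenantiomer gives ent-6), and the enamine thus formed closes the ring by a 6-enolexo aldol onto the methyl ketone through a chair with the side chain, the epimerisable nitro group, the C=N unit and the acid-bound ketone oxygen equatorial, which sets the quaternary C-1 and the tertiary carbinol C-2 with OH trans to CHO and cannot dehydrate because C-1 has no hydrogen; the closest known reactions are the amine-catalysed nitro-Michael/aldol-condensation domino of γ-nitro ketones with β-substituted enals and primary-amine iminium–enamine cascades of α-branched enals with heteroatom nucleophiles.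

**Step 3**
Reactants: 6 (1S,2S,5S,6S)-6-{3-[(tert-butyldimethylsilyl)oxy]propyl}-2-hydroxy-1,2-dimethyl-5-nitrocyclohexane-1-carbaldehyde
Product: 7 (1S,2S,3S,4S)-3-{3-[(tert-butyldimethylsilyl)oxy]propyl}-2-ethenyl-1,2-dimethyl-4-nitrocyclohexan-1-ol
Conditions: Ph3PCH3Br (3.0 equiv), KN(SiMe3)2 (2.9 equiv), THF, −78 to 0 °C
Reagents that add atoms: methyltriphenylphosphonium bromide C[P+](c1ccccc1)(c1ccccc1)c1ccccc1.[Br-]
Why: Wittig methylenation of a non-enolisable aldehyde; the ylide is too weak a base to form the tertiary alkoxide (no retro-aldol) and one equivalent is taken up reversibly by the acidic C–H next to the nitro group, whose configuration is irrelevant.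

**Step 4**
Reactants: 7 (1S,2S,3S,4S)-3-{3-[(tert-butyldimethylsilyl)oxy]propyl}-2-ethenyl-1,2-dimethyl-4-nitrocyclohexan-1-ol
Product: 9 (2S,3S,4S)-2-{3-[(tert-butyldimethylsilyl)oxy]propyl}-3-ethenyl-4-hydroxy-3,4-dimethylcyclohexan-1-one, via sodium nitronate 8 (not isolated)
Conditions: NaOMe, MeOH, 0 °C; then aq. TiCl3, NH4OAc buffer (pH 5–6), rt
Reagents that add atoms: water O
Why: McMurry reductive Nef reaction, in which the nitronate is reduced to the imine and hydrolysed to the ketone near neutral pH, mild enough for the vinyl group, the silyl ether and the now α-positioned C-2 stereocentre.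

**Step 5**
Reactants: 9 (2S,3S,4S)-2-{3-[(tert-butyldimethylsilyl)oxy]propyl}-3-ethenyl-4-hydroxy-3,4-dimethylcyclohexan-1-one; 10 diethyl (1-cyanoethyl)phosphonate
Product: 11 (2Z)-2-[(2R,3S,4S)-2-{3-[(tert-butyldimethylsilyl)oxy]propyl}-3-ethenyl-4-hydroxy-3,4-dimethylcyclohexylidene]propanenitrile
Conditions: 10, NaH (1.0 equiv relative to 10), THF, 0 °C; then 9, 0 to 65 °C
Reagents that add atoms: none
Why: Horner–Wadsworth–Emmons olefination with the preformed, weakly basic phosphonate anion (no enolisation toward C-2); the linear cyano group is smaller than methyl and should take the position syn to the branched ring carbon to minimise A1,3 strain, giving mainly the Z-nitrile, with the minor E isomer removed by chromatography.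

**Step 6**
Reactants: 12 citral (E/Z mixture)
Product: 13 (3S)-3,7-dimethyloct-6-enal [(S)-citronellal]
Conditions: morpholinium salt of (S)-TRIP [(S)-3,3'-bis(2,4,6-triisopropylphenyl)-1,1'-binaphthyl-2,2'-diyl phosphate] (20 mol %), Hantzsch ester (1.1 equiv), THF, 50 °C
Reagents that add atoms: none
Why: Organocatalytic transfer hydrogenation by asymmetric counteranion-directed iminium catalysis; the E and Z iminium ions interconvert and hydride is delivered to one face inside the chiral phosphate ion pair, giving the 3S centre from either alkene isomer.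

**Step 7**
Reactants: 13 (3S)-3,7-dimethyloct-6-enal
Product: 15 (3S)-3,7-dimethyloct-6-en-1-yne, via enol nonaflate 14 (not isolated)
Conditions: C4F9SO2F, P2-Et phosphazene base (2.2 equiv), DMF, −20 °C to rt
Reagents that add atoms: none
Why: One-pot enol nonaflate formation and E2 elimination converts an enolisable aldehyde into the terminal alkyne with the same carbon count; the C-3 stereocentre is not acidic under these conditions.

**Step 8**
Reactants: 16 prop-2-yn-1-ol
Product: 18 (2E)-3-iodo-2-methylprop-2-en-1-ol, via alkenylalane 17 (not isolated)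
Conditions: Me3Al (3 equiv), Cp2ZrCl2 (25 mol %), CH2Cl2, 0 °C to rt; then I2, THF, −30 to 0 °C
Reagents that add atoms: trimethylaluminium C[Al](C)C; iodine [I][I]
Why: Negishi zirconium-catalysed carboalumination adds methyl and aluminium syn across the alkyne with aluminium at the terminus, and iodinolysis with retention gives the E-vinyl iodide.

**Step 9**
Reactants: 18 (2E)-3-iodo-2-methylprop-2-en-1-ol
Product: 19 (2E)-3-iodo-2-methylprop-2-enal
Conditions: MnO2 (10 equiv), CH2Cl2, rt; used directly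
Reagents that add atoms: none
Why: Allylic oxidation with MnO2 stops at the aldehyde and keeps the alkene geometry.

**Step 10**
Reactants: 15 (3S)-3,7-dimethyloct-6-en-1-yne; 19 (2E)-3-iodo-2-methylprop-2-enal
Product: 22 (1E,3R,4E,6S)-1-iodo-2,6,10-trimethylundeca-1,4,9-trien-3-ol, via alkenylborane 20 (not isolated), via alkenylzinc 21 (not isolated)
Conditions: Cy2BH, toluene, 0 °C to rt; Me2Zn, −78 °C; (+)-MIB [(2R)-3-exo-morpholinoisoborneol] (5 mol %), then 19, −10 °C; aq. NH4Cl
Reagents that add atoms: none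
Why: Oppolzer–Walsh sequence of syn-hydroboration of the terminal alkyne (E-alkene), boron-to-zinc transmetalation and amino-alcohol-catalysed asymmetric alkenylzinc addition, in which (+)-MIB directs the alkenyl group to the Re face of the aldehyde to set the 3R carbinol under catalyst control.

**Step 11**
Reactants: 11 (2Z)-2-[(2R,3S,4S)-2-{3-[(tert-butyldimethylsilyl)oxy]propyl}-3-ethenyl-4-hydroxy-3,4-dimethylcyclohexylidene]propanenitrile; 22 (1E,3R,4E,6S)-1-iodo-2,6,10-trimethylundeca-1,4,9-trien-3-ol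
Product: 24 (2Z)-2-[(2R,3S,4S)-2-{3-[(tert-butyldimethylsilyl)oxy]propyl}-4-hydroxy-3-[(3E,5R,6E,8S)-5-hydroxy-4,8,12-trimethyltrideca-3,6,11-trien-1-yl]-3,4-dimethylcyclohexylidene]propanenitrile, via alkylborane 23 (not isolated)
Conditions: 9-BBN (2.5 equiv), THF, rt to 40 °C; then 22, Pd(dppf)Cl2 (5 mol %), AsPh3, Cs2CO3, DMF/THF/H2O, rt
Reagents that add atoms: none
Why: B-alkyl Suzuki–Miyaura coupling; 9-BBN hydroborates only the terminal vinyl group (the tetrasubstituted conjugated alkene and the nitrile are inert, the hydroxyl consumes extra borane), and the coupling retains the E geometry of the vinyl iodide.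

**Step 12**
Reactants: 24 coupled nitrile (name as in step 11)
Product: 25 (2Z)-2-[(2R,3S,4S)-2-{3-[(tert-butyldimethylsilyl)oxy]propyl}-4-hydroxy-3-[(3E,5R,6E,8S)-5-hydroxy-4,8,12-trimethyltrideca-3,6,11-trien-1-yl]-3,4-dimethylcyclohexylidene]propanal
Conditions: i-Bu2AlH (4.5 equiv), CH2Cl2, −78 to −40 °C; aq. KNaC4H4O6
Reagents that add atoms: water O
Why: Partial reduction of the conjugated nitrile with i-Bu2AlH stops at the N-aluminio aldimine, which hydrolyses on work-up to the enal with the Z geometry retained; the two free hydroxyls only consume hydride.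

**Step 13**
Reactants: 25 coupled enal (name as in step 12)
Product: 26 (3E,5R,6E,8S)-1-[(1S,2R,3Z,6S)-2-{3-[(tert-butyldimethylsilyl)oxy]propyl}-6-hydroxy-1,6-dimethyl-3-(1-oxopropan-2-ylidene)cyclohexyl]-4,8,12-trimethyltrideca-3,6,11-trien-5-yl acetate
Conditions: Ac2O, pyridine, DMAP (5 mol %), CH2Cl2, 0 °C
Reagents that add atoms: acetic anhydride CC(=O)OC(C)=O
Why: DMAP-catalysed acetylation of the only unhindered free hydroxyl (the secondary bis-allylic one); the tertiary ring alcohol does not react at 0 °C and the primary alcohol is still silylated.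

**Step 14**
Reactants: 26 silyl-protected acetate (name as in step 13)
Product: 27 (3E,5R,6E,8S)-1-[(1S,2R,3Z,6S)-6-hydroxy-2-(3-hydroxypropyl)-1,6-dimethyl-3-(1-oxopropan-2-ylidene)cyclohexyl]-4,8,12-trimethyltrideca-3,6,11-trien-5-yl acetate (target CNP0259235.1)
Conditions: HF·pyridine, excess pyridine, THF, 0 °C to rt
Reagents that add atoms: none
Why: Buffered fluoride desilylation of the primary silyl ether leaves the bis-allylic acetate, the enal and the tertiary alcohol untouched.

## Compound list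

1 | tert-butyldimethyl(pent-4-en-1-yloxy)silane | C=CCCCO[Si](C)(C)C(C)(C)C | starting material
2 | methacrolein | CC(=C)C=O | starting material
3 | (2E)-6-[(tert-butyldimethylsilyl)oxy]-2-methylhex-2-enal | O=C/C(C)=C/CCCO[Si](C)(C)C(C)(C)C | intermediate
4 | 5-nitropentan-2-one | CC(=O)CCC[N+](=O)[O-] | starting material
5 | (3S)-3-{3-[(tert-butyldimethylsilyl)oxy]propyl}-2-methyl-4-nitro-7-oxooctanal (Michael adduct, formed as its catalyst-bound enamine, C-2/C-4 not fixed) | O=CC(C)[C@H](CCCO[Si](C)(C)C(C)(C)C)C([N+](=O)[O-])CCC(C)=O | intermediate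
6 | (1S,2S,5S,6S)-6-{3-[(tert-butyldimethylsilyl)oxy]propyl}-2-hydroxy-1,2-dimethyl-5-nitrocyclohexane-1-carbaldehyde | O=C[C@@]1(C)[C@H](CCCO[Si](C)(C)C(C)(C)C)[C@@H]([N+](=O)[O-])CC[C@]1(C)O | intermediate
7 | (1S,2S,3S,4S)-3-{3-[(tert-butyldimethylsilyl)oxy]propyl}-2-ethenyl-1,2-dimethyl-4-nitrocyclohexan-1-ol | C=C[C@@]1(C)[C@H](CCCO[Si](C)(C)C(C)(C)C)[C@@H]([N+](=O)[O-])CC[C@]1(C)O | intermediate
8 | sodium nitronate of 7 | C=C[C@@]1(C)[C@H](CCCO[Si](C)(C)C(C)(C)C)C(=[N+]([O-])[O-])CC[C@]1(C)O.[Na+] | intermediate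
9 | (2S,3S,4S)-2-{3-[(tert-butyldimethylsilyl)oxy]propyl}-3-ethenyl-4-hydroxy-3,4-dimethylcyclohexan-1-one | C=C[C@@]1(C)[C@H](CCCO[Si](C)(C)C(C)(C)C)C(=O)CC[C@]1(C)O | intermediate
10 | diethyl (1-cyanoethyl)phosphonate | CCOP(=O)(OCC)C(C)C#N | starting material
11 | (2Z)-2-[(2R,3S,4S)-2-{3-[(tert-butyldimethylsilyl)oxy]propyl}-3-ethenyl-4-hydroxy-3,4-dimethylcyclohexylidene]propanenitrile | C=C[C@@]1(C)[C@H](CCCO[Si](C)(C)C(C)(C)C)/C(=C(/C)C#N)CC[C@]1(C)O | intermediate
12 | citral (3,7-dimethylocta-2,6-dienal, E/Z mixture) | CC(C)=CCCC(C)=CC=O | starting material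
13 | (3S)-3,7-dimethyloct-6-enal | C[C@@H](CCC=C(C)C)CC=O | intermediate
14 | (3S)-3,7-dimethylocta-1,6-dien-1-yl nonafluorobutane-1-sulfonate (E/Z) | C[C@@H](CCC=C(C)C)C=COS(=O)(=O)C(F)(F)C(F)(F)C(F)(F)C(F)(F)F | intermediate
15 | (3S)-3,7-dimethyloct-6-en-1-yne | C#C[C@@H](C)CCC=C(C)C | intermediate
16 | prop-2-yn-1-ol | C#CCO | starting material
17 | dimethylaluminium (2E)-3-(dimethylalumanyl)-2-methylprop-2-en-1-olate | C[Al](C)/C=C(\C)CO[Al](C)C | intermediate
18 | (2E)-3-iodo-2-methylprop-2-en-1-ol | OC/C(C)=C/I | intermediate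
19 | (2E)-3-iodo-2-methylprop-2-enal | O=C/C(C)=C/I | intermediate
20 | dicyclohexyl[(1E,3S)-3,7-dimethylocta-1,6-dien-1-yl]borane | C1CCCCC1B(/C=C/[C@@H](C)CCC=C(C)C)C1CCCCC1 | intermediate
21 | [(1E,3S)-3,7-dimethylocta-1,6-dien-1-yl](methyl)zinc | C[Zn]/C=C/[C@@H](C)CCC=C(C)C | intermediate
22 | (1E,3R,4E,6S)-1-iodo-2,6,10-trimethylundeca-1,4,9-trien-3-ol | O[C@H](/C=C/[C@@H](C)CCC=C(C)C)/C(C)=C/I | intermediate
23 | (2Z)-2-[(2R,3S,4S)-3-[2-(9-borabicyclo[3.3.1]nonan-9-yl)ethyl]-2-{3-[(tert-butyldimethylsilyl)oxy]propyl}-4-hydroxy-3,4-dimethylcyclohexylidene]propanenitrile | C(CB1C2CCCC1CCC2)[C@@]1(C)[C@H](CCCO[Si](C)(C)C(C)(C)C)/C(=C(/C)C#N)CC[C@]1(C)O | intermediate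
24 | (2Z)-2-[(2R,3S,4S)-2-{3-[(tert-butyldimethylsilyl)oxy]propyl}-4-hydroxy-3-[(3E,5R,6E,8S)-5-hydroxy-4,8,12-trimethyltrideca-3,6,11-trien-1-yl]-3,4-dimethylcyclohexylidene]propanenitrile | O[C@H](/C=C/[C@@H](C)CCC=C(C)C)/C(C)=C/CC[C@@]1(C)[C@H](CCCO[Si](C)(C)C(C)(C)C)/C(=C(/C)C#N)CC[C@]1(C)O | intermediate
25 | (2Z)-2-[(2R,3S,4S)-2-{3-[(tert-butyldimethylsilyl)oxy]propyl}-4-hydroxy-3-[(3E,5R,6E,8S)-5-hydroxy-4,8,12-trimethyltrideca-3,6,11-trien-1-yl]-3,4-dimethylcyclohexylidene]propanal | O[C@H](/C=C/[C@@H](C)CCC=C(C)C)/C(C)=C/CC[C@@]1(C)[C@H](CCCO[Si](C)(C)C(C)(C)C)/C(=C(/C)C=O)CC[C@]1(C)O | intermediate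
26 | (3E,5R,6E,8S)-1-[(1S,2R,3Z,6S)-2-{3-[(tert-butyldimethylsilyl)oxy]propyl}-6-hydroxy-1,6-dimethyl-3-(1-oxopropan-2-ylidene)cyclohexyl]-4,8,12-trimethyltrideca-3,6,11-trien-5-yl acetate | CC(=O)O[C@H](/C=C/[C@@H](C)CCC=C(C)C)/C(C)=C/CC[C@@]1(C)[C@H](CCCO[Si](C)(C)C(C)(C)C)/C(=C(/C)C=O)CC[C@]1(C)O | intermediate
27 | (3E,5R,6E,8S)-1-[(1S,2R,3Z,6S)-6-hydroxy-2-(3-hydroxypropyl)-1,6-dimethyl-3-(1-oxopropan-2-ylidene)cyclohexyl]-4,8,12-trimethyltrideca-3,6,11-trien-5-yl acetate | CC(=O)O[C@H](/C=C/[C@@H](C)CCC=C(C)C)/C(C)=C/CC[C@@]1(C)[C@H](CCCO)/C(=C(/C)C=O)CC[C@]1(C)O | target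

## Step count and risks

Total: 14 steps. Longest linear sequence: 9 steps (1, 2, 3, 4, 5, 11, 12, 13, 14).

**Step 2 (the proposed new domino).** Possible failures are sluggish iminium formation from the α-branched enal, closure in the other aldol sense (ketone enamine onto the aldehyde, followed by dehydration), or the opposite facial sense. The fallback uses only known reactions, sets out from 1 and comes back at 6. Ozonolysis of 1 (O3, CH2Cl2, −78 °C; PPh3) gives 4-[(tert-butyldimethylsilyl)oxy]butanal F1. Henry reaction with nitromethane gives 5-[(tert-butyldimethylsilyl)oxy]-1-nitropentan-2-ol F2, and MsCl/Et3N dehydration gives tert-butyldimethyl{[(4E)-5-nitropent-4-en-1-yl]oxy}silane F3. Hayashi–Jørgensen Michael addition of propanal to F3 with (R)-α,α-diphenylprolinol trimethylsilyl ether (well-established facial sense) gives (2S,3S)-6-[(tert-butyldimethylsilyl)oxy]-2-methyl-3-(nitromethyl)hexanal F4, which already has the C-6 configuration of 6. Base-catalysed nitro-Michael addition of F4 to methyl vinyl ketone gives keto aldehyde 5, now isolated, and an amino-acid-catalysed 6-enolexo aldolization (L-proline or pyrrolidine/AcOH) closes it to 6.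

**Step 5 (olefination of the hindered ketone and Z/E control).** The phosphonate anion may fail to add to a ketone flanked by a tertiary and a quaternary carbon, or the Z/E ratio may be poor. The fallback sets out from 9 and comes back at 25. Addition of isopropenylmagnesium bromide with CeCl3 to 9 gives (2S,3S,4S)-2-{3-[(tert-butyldimethylsilyl)oxy]propyl}-3-ethenyl-3,4-dimethyl-1-(prop-1-en-2-yl)cyclohexane-1,4-diol F5. Reversible 1,3-transposition with Ph3SiOReO3 gives (2Z)-2-[(2R,3S,4S)-2-{3-[(tert-butyldimethylsilyl)oxy]propyl}-3-ethenyl-4-hydroxy-3,4-dimethylcyclohexylidene]propan-1-ol F6; the unwanted E isomer is re-equilibrated with the same catalyst. Hydroboration with 9-BBN and Pd(dppf)Cl2-catalysed coupling with 22, as in step 11, gives (2Z)-2-[(2R,3S,4S)-2-{3-[(tert-butyldimethylsilyl)oxy]propyl}-4-hydroxy-3-[(3E,5R,6E,8S)-5-hydroxy-4,8,12-trimethyltrideca-3,6,11-trien-1-yl]-3,4-dimethylcyclohexylidene]propan-1-ol F7. TEMPO/PhI(OAc)2 then oxidises only the primary allylic alcohol to give 25.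

**Step 10 (catalyst-controlled alkenylzinc addition to the β-iodo enal).** The risk is insufficient selectivity at C-3 of 22, whose epimer is hard to separate because the second stereocentre is remote. The fallback sets out from 15 and 19 and comes back at 22. Addition of alkenylzinc 21 to 19 without the amino alcohol gives (1E,4E,6S)-1-iodo-2,6,10-trimethylundeca-1,4,9-trien-3-ol as a C-3 epimer mixture F8. MnO2 oxidation gives (1E,4E,6S)-1-iodo-2,6,10-trimethylundeca-1,4,9-trien-3-one F9. Corey–Bakshi–Shibata reduction with (S)-2-methyl-CBS-oxazaborolidine and catecholborane (toluene, −78 °C), in which the α-methyl-β-iodovinyl group acts as the large substituent, returns the 3R alcohol 22.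

## Further compounds

F1 | step 2 | 4-[(tert-butyldimethylsilyl)oxy]butanal | O=CCCCO[Si](C)(C)C(C)(C)C
F2 | step 2 | 5-[(tert-butyldimethylsilyl)oxy]-1-nitropentan-2-ol (racemic) | [O-][N+](=O)CC(O)CCCO[Si](C)(C)C(C)(C)C
F3 | step 2 | tert-butyldimethyl{[(4E)-5-nitropent-4-en-1-yl]oxy}silane | [O-][N+](=O)/C=C/CCCO[Si](C)(C)C(C)(C)C
F4 | step 2 | (2S,3S)-6-[(tert-butyldimethylsilyl)oxy]-2-methyl-3-(nitromethyl)hexanal | O=C[C@@H](C)[C@H](CCCO[Si](C)(C)C(C)(C)C)C[N+](=O)[O-]
F5 | step 5 | (2S,3S,4S)-2-{3-[(tert-butyldimethylsilyl)oxy]propyl}-3-ethenyl-3,4-dimethyl-1-(prop-1-en-2-yl)cyclohexane-1,4-diol (C-1 epimers) | C=C[C@@]1(C)[C@H](CCCO[Si](C)(C)C(C)(C)C)C(O)(C(C)=C)CC[C@]1(C)O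
F6 | step 5 | (2Z)-2-[(2R,3S,4S)-2-{3-[(tert-butyldimethylsilyl)oxy]propyl}-3-ethenyl-4-hydroxy-3,4-dimethylcyclohexylidene]propan-1-ol | C=C[C@@]1(C)[C@H](CCCO[Si](C)(C)C(C)(C)C)/C(=C(/C)CO)CC[C@]1(C)O
F7 | step 5 | (2Z)-2-[(2R,3S,4S)-2-{3-[(tert-butyldimethylsilyl)oxy]propyl}-4-hydroxy-3-[(3E,5R,6E,8S)-5-hydroxy-4,8,12-trimethyltrideca-3,6,11-trien-1-yl]-3,4-dimethylcyclohexylidene]propan-1-ol | O[C@H](/C=C/[C@@H](C)CCC=C(C)C)/C(C)=C/CC[C@@]1(C)[C@H](CCCO[Si](C)(C)C(C)(C)C)/C(=C(/C)CO)CC[C@]1(C)O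
F8 | step 10 | (1E,4E,6S)-1-iodo-2,6,10-trimethylundeca-1,4,9-trien-3-ol (C-3 epimer mixture) | OC(/C=C/[C@@H](C)CCC=C(C)C)/C(C)=C/I
F9 | step 10 | (1E,4E,6S)-1-iodo-2,6,10-trimethylundeca-1,4,9-trien-3-one | O=C(/C=C/[C@@H](C)CCC=C(C)C)/C(C)=C/I
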